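| setting | west | north-west | flask |
|---|---|---|---|
| substrate | 17 mM | 38 mM | 25 mM |
| reagent in the second phase | 25 mM | 25 mM | 25.0 mM |
| remark | run made earlier | run made earlier |  |
| time |  |  | 2.0 d |
| volume of the second phase over the first |  |  | 1.0 |

| run | time / h | target / % |
|---|---|---|
| west | 2.00 | 0 |
| west | 6.00 | 1.9 |
| west | 10.0 | 5.1 |
| west | 15.0 | 8.6 |
| west | 25.0 | 13.8 |
| west | 30.0 | 16.0 |
| west | 40.0 | 18.9 |
| north-west | 6.00 | 1.7 |
| north-west | 12.0 | 3.4 |
| north-west | 15.0 | 4.9 |
| north-west | 20.0 | 5.8 |
| north-west | 30.0 | 6.9 |
| north-west | 40.0 | 7.6 |

(readings scatter by 0.3 percentage points)

- a species is counted by the substrate in it: one side product counts as two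
- in the second phase: reagent in the second phase; everything else is in the first
- charges count per volume of the first phase; a concentration in a rate is the amount of a species over the volume of its own phase; every rate counts per litre of the first phase
- what was read earlier has a scatter of 0.3 percentage points, one standard deviation
- on the list of suspects stand: reagent in the reaction phase <-> reagent in the second phase; substrate + reagent in the reaction phase -> target; reagent in the reaction phase + target -> over-reacted product; substrate + target -> side product; target <-> isomer of the product
- the earlier runs hold the two phases in the same ratio of volumes as the flask asked about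

- red: doubling the amount of reagent in the second phase, all else as stated
- amber: doubling the transfer coefficient of the reagent in the second phase, all else as stated

1. how much target there is at 2.0 d, in percent of the substrate charged
2. the change that raises the amount of target at 2.0 d, in percent of the substrate charged most ("none" if none brings more than 2 percentage points) (red / amber / none)
3. amount of target at 2.0 d, in percent of the substrate charged, after red

Target climbs in a flask while it is made faster than it is used up, and I assume the loss grows in step with the target present. I read making as the rise from 6.00 h to 15.0 h: 0.179 d⁻¹ of the charge in the west run, 0.0853 d⁻¹ in the north-west run. Making over making minus the rise from 30.0 h to 40.0 h gives the balance at that stretch, 1.64 and 1.25. Balance times the target then present is the share at which target would stop rising, a quasi-steady level; I call it the ceiling. Between the runs, this flask gets 17.3%, with making 0.126 d⁻¹.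

What must I know well? In this flask, a ceiling higher by a quarter adds 1.6 percentage points, making higher by a quarter adds 1.2 points, and the west lag of 3.45 h would take off 0.44 points, so I drop it. Closing exponentially on the ceiling, I get 13.2%. If red doubles making, ceiling and target double, to 26.4%; amber I cannot read from these runs and rank behind red.

The forecast says 13.2% (from 11.8% to 14.8%), red, and 23% (from 18.5% to 27%), holding that “supply of reagent through the phase boundary limits the reaction”.

The flask gives 13.8%; red adds 9.1 points, reaching 22.9%, and amber adds 4.6 points.

    reagent in the reaction phase ⇌ reagent in the second phase, rate k1*([reagent in the reaction phase] - [reagent in the second phase]/K1) per volume of the first phase (partition coefficient = 1.10, kL = 4.50 × 10⁻⁶ s⁻¹)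
    substrate + reagent in the reaction phase → target (k = 0.00130 M⁻¹ s⁻¹)
    reagent in the reaction phase + target → over-reacted product (k = 6.60 × 10⁻⁴ M⁻¹ s⁻¹)
    substrate + target → side product (k = 5.70 × 10⁻⁴ M⁻¹ s⁻¹)
    target ⇌ isomer of the product (K = 0.280, k = 5.60 × 10⁻⁶ s⁻¹)

At 2.00 d this flask makes target 1.16 times as fast as it uses it up, each step taken net. My ceiling of 17.3% stands above that 13.8% and above the same flask read at 5.00 d, which holds 14.4% of target and 60.1% of side product.

The numbers in the tables come from a simulation with made-up constants, and the scatter is random.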